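**Assumption:** colupone has no stereocentre (each quaternary ring carbon carries two identical prenyl groups), so the achiral compound is the only form to be made; tautomers are counted as one compound and the target is drawn as in the given SMILES.

## Retrosynthetic overview

- Colupone ⇐ four ring C-prenyl groups, each traced back to a tertiary allyl C–O bond: a ring oxygen is O-alkylated as its 1,1-dimethylallyl ether, which passes the allyl unit to the neighbouring ring carbon by [3,3] shift.
- All four O-alkylation/shift cycles (two aromatic, two dearomatising) run in one flask from phlorisobutyrophenone and tert-butyl 2-methylbut-3-en-2-yl carbonate under Pd(0).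
- Phlorisobutyrophenone ⇐ Friedel–Crafts acylation of phloroglucinol with isobutyryl chloride; the carbonate ⇐ 2-methylbut-3-en-2-ol + Boc2O.
- No ring is built: the carbocycle is the phloroglucinol ring, dearomatised in the last step.

## Route

Step 1
Reactants: 1 phloroglucinol (benzene-1,3,5-triol); 2 isobutyryl chloride (2-methylpropanoyl chloride)
Product: 3 phlorisobutyrophenone [2-methyl-1-(2,4,6-trihydroxyphenyl)propan-1-one]
Conditions: AlCl3 (3.5 equiv), PhNO2, rt → 65 °C; then ice/1 M HCl
Reagents that add atoms: none
Why: Friedel–Crafts C-acylation of the strongly activated triol, where the first acyl group deactivates the ring so that mono-acylation prevails; no stereocentre is formed.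

Step 2
Reactants: 4 2-methylbut-3-en-2-ol; 5 di-tert-butyl dicarbonate
Product: 7 tert-butyl 2-methylbut-3-en-2-yl carbonate, via lithium 2-methylbut-3-en-2-olate 6 (not isolated)
Conditions: n-BuLi (1.05 equiv), THF, −78 → 0 °C; then 5, 0 °C → rt; H2O work-up
Reagents that add atoms: none
Why: Alkoxycarbonylation (O-Boc formation) of the pre-formed lithium alkoxide, which acylates cleanly where the neutral hindered tertiary alcohol does not.

Step 3
Reactants: 3 phlorisobutyrophenone; 7 tert-butyl 2-methylbut-3-en-2-yl carbonate (4.6 equiv)
Product: 15 colupone, via tert-prenyl aryl ether 8 (not isolated), via monoprenyl phenol 9 (not isolated), via second tert-prenyl ether 10 (not isolated), via deoxycohumulone 11 (not isolated), via third tert-prenyl ether 12 (not isolated), via colupulone 13 (not isolated), via enol tert-prenyl ether 14 (not isolated)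
Conditions: Pd(PPh3)4 (5 mol %), 7 added over 4 h, degassed 1,4-dioxane, 25 → 90 °C, Ar; stop by LC-MS when 13 is consumed
Reagents that add atoms: none
Why: Proposed new method: a four-cycle relay in which Pd(0) ionises 7 (loss of CO2, t-BuO− as internal base) and the most acidic free ring O–H (the non-chelated one each time, becoming more acidic as the ring dearomatises) attacks the tertiary terminus of the π-prenyl complex to form the C–O bond; each 1,1-dimethylallyl ether then delivers a linear prenyl group to the flanking ring carbon by [3,3] shift (aromatic Claisen for 8 and 10, dearomative Claisen for 12 and 14, with any Pd-mediated ionisation–recombination of the ether giving the same linear C-prenyl product) and tautomerisation regenerates an O–H for the next cycle, so the sequence should stop once both ring CH positions are quaternary; the closest known chemistry is the Pd-catalysed decarboxylative O-reverse-prenylation of phenols followed by thermal aromatic Claisen rearrangement, which has not been run as a relay or on dearomatised acylphloroglucinol enols; no stereocentre is formed.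

## Compound list

1 | phloroglucinol (benzene-1,3,5-triol) | Oc1cc(O)cc(O)c1 | starting material
2 | isobutyryl chloride (2-methylpropanoyl chloride) | CC(C)C(=O)Cl | starting material
3 | phlorisobutyrophenone, 2-methyl-1-(2,4,6-trihydroxyphenyl)propan-1-one | CC(C)C(=O)c1c(O)cc(O)cc1O | intermediate
4 | 2-methylbut-3-en-2-ol | CC(C)(O)C=C | starting material
5 | di-tert-butyl dicarbonate (Boc2O) | CC(C)(C)OC(=O)OC(=O)OC(C)(C)C | starting material
6 | lithium 2-methylbut-3-en-2-olate | [Li+].[O-]C(C)(C)C=C | intermediate
7 | tert-butyl 2-methylbut-3-en-2-yl carbonate | C=CC(C)(C)OC(=O)OC(C)(C)C | intermediate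
8 | 1-[2,6-dihydroxy-4-(2-methylbut-3-en-2-yloxy)phenyl]-2-methylpropan-1-one | CC(C)C(=O)c1c(O)cc(OC(C)(C)C=C)cc1O | intermediate
9 | 1-[2,4,6-trihydroxy-3-(3-methylbut-2-en-1-yl)phenyl]-2-methylpropan-1-one | CC(C)C(=O)c1c(O)cc(O)c(CC=C(C)C)c1O | intermediate
10 | 1-[2,6-dihydroxy-4-(2-methylbut-3-en-2-yloxy)-3-(3-methylbut-2-en-1-yl)phenyl]-2-methylpropan-1-one | CC(C)C(=O)c1c(O)cc(OC(C)(C)C=C)c(CC=C(C)C)c1O | intermediate
11 | deoxycohumulone, 1-[2,4,6-trihydroxy-3,5-bis(3-methylbut-2-en-1-yl)phenyl]-2-methylpropan-1-one | CC(C)C(=O)c1c(O)c(CC=C(C)C)c(O)c(CC=C(C)C)c1O | intermediate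
12 | 1-[2,6-dihydroxy-4-(2-methylbut-3-en-2-yloxy)-3,5-bis(3-methylbut-2-en-1-yl)phenyl]-2-methylpropan-1-one | CC(C)C(=O)c1c(O)c(CC=C(C)C)c(OC(C)(C)C=C)c(CC=C(C)C)c1O | intermediate
13 | colupulone, 3,5-dihydroxy-2-(2-methylpropanoyl)-4,6,6-tris(3-methylbut-2-en-1-yl)cyclohexa-2,4-dien-1-one | CC(C)C(=O)C1=C(O)C(CC=C(C)C)=C(O)C(CC=C(C)C)(CC=C(C)C)C1=O | intermediate
14 | 3-hydroxy-5-(2-methylbut-3-en-2-yloxy)-2-(2-methylpropanoyl)-4,6,6-tris(3-methylbut-2-en-1-yl)cyclohexa-2,4-dien-1-one | CC(C)C(=O)C1=C(O)C(CC=C(C)C)=C(OC(C)(C)C=C)C(CC=C(C)C)(CC=C(C)C)C1=O | intermediate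
15 | colupone, 5-hydroxy-4-(2-methylpropanoyl)-2,2,6,6-tetrakis(3-methylbut-2-en-1-yl)cyclohex-4-ene-1,3-dione | CC(C)=CCC1(CC=C(C)C)C(=O)C(C(=O)C(C)C)=C(O)C(CC=C(C)C)(CC=C(C)C)C1=O | target

## Step count and risks

Total step count: 3. Longest linear sequence: 2 steps (1 → 3 → 15, or 4 → 7 → 15).

**Most likely to fail, in order:**

**Step 3 (the proposed relay).** The risks are:
- incomplete relay, stalling at 11 or 13;
- loss of 7 as isoprene by β-hydride elimination from the π-prenyl complex;
- a fifth prenylation at the acyl-bearing carbon if 7 is overcharged;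
- air oxidation of the lupulone-type intermediates.

The regiochemistry of O-alkylation is less critical than it looks, because every ring oxygen flanks one of the two carbons that must be prenylated. The fallback uses known base-mediated C-prenylation and makes no C–O ether at all. It sets out from 3, which is treated with prenyl bromide (2.1 equiv) in aqueous KOH at 0 °C to give deoxycohumulone 11, isolated this time. Alkylative dearomatisation of 11 with more prenyl bromide (2.4 equiv) and NaOMe in MeOH at 0 °C under argon then passes through colupulone 13 and comes back to the route at 15. No new compound is made.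

**Step 2 (tertiary carbonate).** Acylation of the hindered tertiary alkoxide can be incomplete, and the volatile, heat-sensitive product can be lost on distillation. The fallback avoids the tertiary alcohol. It sets out from 5 and commercial prenol (3-methylbut-2-en-1-ol), which with DMAP (10 mol %) in CH2Cl2 at rt give the primary carbonate tert-butyl 3-methylbut-2-en-1-yl carbonate F2. F2 is used in step 3 in place of 7. Because Pd(0) ionises both carbonates to the same π-(1,1-dimethylallyl)palladium complex, the fallback comes back to the route at 8.

**Step 1 (Friedel–Crafts acylation).** O-acylation, diacylation and a tedious removal of nitrobenzene can lower the yield. The fallback is a Houben–Hoesch reaction. It sets out from 1, which with isobutyronitrile, ZnCl2 and HCl gas in Et2O at 0 °C precipitates the ketiminium salt 2-methyl-1-(2,4,6-trihydroxyphenyl)propan-1-iminium chloride F1. Hydrolysis of F1 in boiling water comes back to the route at 3.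

## Further compounds

F1 | step 1 | 2-methyl-1-(2,4,6-trihydroxyphenyl)propan-1-iminium chloride | CC(C)C(=[NH2+])c1c(O)cc(O)cc1O.[Cl-]
F2 | step 2 | tert-butyl 3-methylbut-2-en-1-yl carbonate | CC(C)=CCOC(=O)OC(C)(C)C
F0 | step 3 | none | none
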